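**Plan**

- Numbering used: cyclohexane C-1 (CH–OAc), C-2 (CMe2), C-3 (CH with side chain), C-4 (C(Me)OH), C-5 and C-6 (CH2); side chain C-1' to C-5', with C-3' the carbinol carbon. The retrosynthesis cuts the aryl ether O–C-5', then C-3'–C-4' (allyl addition), then the ring bonds C-1–C-6 and C-4–C-5 together (Diels–Alder with an ethylene equivalent).
- Enabling feature: C-1 and C-4 are para on the cyclohexane, both carry oxygen, and the C-5–C-6 unit between them is unsubstituted. They can therefore be the two bridgeheads of a bicyclo[2.2.2]oct-2-ene, whose extra etheno bridge is later excised with carbon-to-oxygen exchange at both bridgeheads.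
- Forward order: the ring of 4,4-dimethylcyclohexa-2,5-dienone becomes a temporary cyclohexa-1,3-diene ring (conjugate addition, 1,3-carbonyl transposition, silyl dienol ether). The Diels–Alder reaction closes the target ring across it, and ozonolysis/Baeyer–Villiger oxidation opens the temporary ring. Ketone reduction, acetylation, side-chain allylation/ozonolysis and Mitsunobu etherification finish the route.
- Stereochemistry: C-3 from the ligand-controlled conjugate addition; C-4 from the diene face attacked (anti to the side chain) and retention in the Baeyer–Villiger step; C-1 from equatorial hydride attack on the 2,2-dimethyl ketone; C-3' from a chiral allylborane.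

Key step: step 6

Assumption: for the ferrocenyl diphosphine of step 1, the enantiomer named is taken to be the one that gives the drawn configuration (its antipode is used in the same way if the sense of induction is the reverse); the allylborane of step 12 is used as the enantiomer that delivers the drawn configuration; compound 1 is taken as a commercial material.

**Route**

Step 1
Reactants: 1 4,4-dimethylcyclohexa-2,5-dien-1-one; 2 2-(2-bromoethyl)-2-methyl-1,3-dioxolane
Product: 5 (5R,6R)-4,4,6-trimethyl-5-[2-(2-methyl-1,3-dioxolan-2-yl)ethyl]cyclohex-2-en-1-one, via Grignard reagent 3 (not isolated), via bromomagnesium dienolate 4 (not isolated)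
Conditions: 2, Mg, THF, 25 °C; then 1, CuBr·SMe2 (5 mol%), (R)-1-[(Sp)-2-(diphenylphosphino)ferrocenyl]ethyldicyclohexylphosphine (6 mol%), t-BuOMe, −78 °C; then MeI, DMPU, −78 to 0 °C
Reagents that add atoms: iodomethane, CI
Why: Copper-catalysed asymmetric conjugate addition of the Grignard reagent desymmetrizes 1, the chiral ligand choosing one enantiotopic face of either enone unit and so fixing the side-chain stereocenter (5R), and the magnesium enolate is then C-methylated trans to the new substituent (tandem conjugate addition/enolate alkylation; this methyl-bearing center becomes sp2 again in step 5).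

Step 2
Reactants: 5 (5R,6R)-4,4,6-trimethyl-5-[2-(2-methyl-1,3-dioxolan-2-yl)ethyl]cyclohex-2-en-1-one
Product: 6 3,5,5-trimethyl-4-[2-(2-methyl-1,3-dioxolan-2-yl)ethyl]-7-oxabicyclo[4.1.0]heptan-2-one (epoxide anti to the side chain)
Conditions: H2O2 (30% aq.), NaOH (cat.), MeOH, 0 °C to rt
Reagents that add atoms: hydrogen peroxide, OO
Why: Weitz–Scheffer nucleophilic epoxidation, in which hydroperoxide should add to the enone β-carbon anti to the side chain and the enolate closes the epoxide; the epoxide configuration and any epimerization at the α-methyl carbon are of no consequence later.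

Step 3
Reactants: 6 3,5,5-trimethyl-4-[2-(2-methyl-1,3-dioxolan-2-yl)ethyl]-7-oxabicyclo[4.1.0]heptan-2-one
Product: 7 (1R,4S,5R)-4,6,6-trimethyl-5-[2-(2-methyl-1,3-dioxolan-2-yl)ethyl]cyclohex-2-en-1-ol
Conditions: N2H4·H2O, AcOH (cat.), MeOH, 0 °C to rt
Reagents that add atoms: none
Why: Wharton transposition, in which the hydrazone of the α,β-epoxy ketone opens the epoxide to a vinyl diazene that loses N2, moving the oxygen to the carbon next to the gem-dimethyl group and the double bond to C-2=C-3.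

Step 4
Reactants: 7 (1R,4S,5R)-4,6,6-trimethyl-5-[2-(2-methyl-1,3-dioxolan-2-yl)ethyl]cyclohex-2-en-1-ol
Product: 8 (4S,5R)-4,6,6-trimethyl-5-[2-(2-methyl-1,3-dioxolan-2-yl)ethyl]cyclohex-2-en-1-one
Conditions: Dess–Martin periodinane, NaHCO3, CH2Cl2, rt
Reagents that add atoms: none
Why: Dess–Martin oxidation of the secondary allylic alcohol gives the transposed enone under buffered conditions that leave the dioxolane intact.

Step 5
Reactants: 8 (4S,5R)-4,6,6-trimethyl-5-[2-(2-methyl-1,3-dioxolan-2-yl)ethyl]cyclohex-2-en-1-one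
Product: 9 tert-butyldimethyl{[(5R)-4,6,6-trimethyl-5-[2-(2-methyl-1,3-dioxolan-2-yl)ethyl]cyclohexa-1,3-dien-1-yl]oxy}silane
Conditions: TBSOTf, Et3N, CH2Cl2, 0 °C to rt
Reagents that add atoms: tert-butyldimethylsilyl trifluoromethanesulfonate, CC(C)(C)[Si](C)(C)OS(=O)(=O)C(F)(F)F
Why: Soft enolization (silyl dienol ether formation): O-silylation followed by loss of the γ-proton, the only enolizable position because the α'-carbon is quaternary, should give the linear 1-silyloxy-1,3-diene regiospecifically.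

Step 6
Reactants: 9 tert-butyldimethyl{[(5R)-4,6,6-trimethyl-5-[2-(2-methyl-1,3-dioxolan-2-yl)ethyl]cyclohexa-1,3-dien-1-yl]oxy}silane; 10 phenyl vinyl sulfone
Product: 11 4-(tert-butyldimethylsilyloxy)-1,5,5-trimethyl-6-[2-(2-methyl-1,3-dioxolan-2-yl)ethyl]-8-(phenylsulfonyl)bicyclo[2.2.2]oct-2-ene (side chain syn to the C-2=C-3 bridge; epimers at the sulfonyl carbon)
Conditions: 10 (3 equiv), BHT (cat.), toluene, 120 °C, sealed tube
Reagents that add atoms: none
Why: Thermal, concerted but asynchronous [4+2] cycloaddition of normal electron demand between the s-cis-locked, donor-substituted diene of 9 and the electron-poor alkene of 10, which stands in for ethylene; the closest known reaction type is the Diels–Alder reaction of 1-alkoxy- or 1-silyloxycyclohexa-1,3-dienes with vinyl sulfones to give bicyclo[2.2.2]octenes. The cyclohexane ring of the target is closed as a six-membered carbocycle by suprafacial bonding of both diene termini to the two alkene carbons, which makes the diene ring the temporary second ring of a bicyclo[2.2.2]oct-2-ene. The two new bridgehead stereocenters (C–OSi and C–Me) are set together by the face of the diene that is attacked, and this is controlled by the existing side-chain stereocenter next to the methyl-bearing terminus: the dienophile should come in anti to the side chain, so that the side chain ends up syn to the etheno bridge. The selectivity needed is π-facial only; it is secured because the gem-dimethyl carbon shows one methyl to each face, so that the two faces differ only in H against CH2R at the neighbouring carbon. The configuration at the sulfonyl carbon and the regiochemistry (sulfonyl expected next to the silyloxy bridgehead) are of no consequence, since the sulfonyl group is removed in step 7.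

Step 7
Reactants: 11 4-(tert-butyldimethylsilyloxy)-1,5,5-trimethyl-6-[2-(2-methyl-1,3-dioxolan-2-yl)ethyl]-8-(phenylsulfonyl)bicyclo[2.2.2]oct-2-ene
Product: 12 4-(tert-butyldimethylsilyloxy)-1,5,5-trimethyl-6-[2-(2-methyl-1,3-dioxolan-2-yl)ethyl]bicyclo[2.2.2]oct-2-ene ((6R), side chain syn to the C-2=C-3 bridge)
Conditions: Na(Hg) (6%), Na2HPO4, MeOH/THF, −20 to 0 °C
Reagents that add atoms: none
Why: Reductive desulfonylation with sodium amalgam replaces C–SO2Ph by C–H, so that all regio- and stereoisomers of 11 converge on one compound and the vinyl sulfone has served as an ethylene equivalent.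

Step 8
Reactants: 12 4-(tert-butyldimethylsilyloxy)-1,5,5-trimethyl-6-[2-(2-methyl-1,3-dioxolan-2-yl)ethyl]bicyclo[2.2.2]oct-2-ene
Product: 13 1-(tert-butyldimethylsilyloxy)-2,2,4-trimethyl-3-[2-(2-methyl-1,3-dioxolan-2-yl)ethyl]cyclohexane-1,4-dicarbaldehyde (both formyl groups cis to the side chain)
Conditions: O3, CH2Cl2, −78 °C; PPh3, −78 °C to rt
Reagents that add atoms: ozone, [O-][O+]=O
Why: Ozonolysis with reductive work-up cleaves the only C=C bond, the strained etheno bridge, to a cis-1,4-dialdehyde without touching a stereocenter.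

Step 9
Reactants: 13 1-(tert-butyldimethylsilyloxy)-2,2,4-trimethyl-3-[2-(2-methyl-1,3-dioxolan-2-yl)ethyl]cyclohexane-1,4-dicarbaldehyde
Product: 15 (3S,4R)-4-hydroxy-2,2,4-trimethyl-3-[2-(2-methyl-1,3-dioxolan-2-yl)ethyl]cyclohexan-1-one, via bis-formate 14 (not isolated)
Conditions: mCPBA (2.2 equiv), NaHCO3, CH2Cl2, 0 °C; aq. Na2S2O3; then K2CO3, MeOH, rt
Reagents that add atoms: 3-chloroperoxybenzoic acid, OOC(=O)c1cccc(Cl)c1
Why: Double Baeyer–Villiger oxidation of aldehydes on fully substituted carbons, in which the tertiary C–Me carbon and the α-silyloxy carbon should migrate in preference to hydrogen with retention, so that methanolysis of the formates releases the tertiary alcohol (oxygen cis to the side chain) and, by collapse of the silyl hemiketal, the ketone.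

Step 10
Reactants: 15 (3S,4R)-4-hydroxy-2,2,4-trimethyl-3-[2-(2-methyl-1,3-dioxolan-2-yl)ethyl]cyclohexan-1-one
Product: 17 4-[(1S,3R,6R)-3,6-dihydroxy-2,2,6-trimethylcyclohexyl]butan-2-one, via diol ketal 16 (not isolated)
Conditions: LiBH(s-Bu)3 (L-Selectride, 3 equiv), THF, −78 °C; then 1 M aq. HCl, THF, rt
Reagents that add atoms: water, O
Why: Diastereoselective ketone reduction in which the bulky hydride attacks the 2,2-dimethylcyclohexanone from the equatorial side (as with 4,4-dimethyl-3-oxo steroids) to give the axial alcohol trans to the side chain, after which the acidic work-up hydrolyses the dioxolane to the methyl ketone.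

Step 11
Reactants: 17 4-[(1S,3R,6R)-3,6-dihydroxy-2,2,6-trimethylcyclohexyl]butan-2-one
Product: 18 (1R,3S,4R)-4-hydroxy-2,2,4-trimethyl-3-(3-oxobutyl)cyclohexyl acetate
Conditions: Ac2O, pyridine, DMAP (cat.), CH2Cl2, rt
Reagents that add atoms: acetic anhydride, CC(=O)OC(C)=O
Why: DMAP-catalysed acylation is selective for the secondary hydroxyl, since the tertiary hydroxyl does not react under these conditions.

Step 12
Reactants: 18 (1R,3S,4R)-4-hydroxy-2,2,4-trimethyl-3-(3-oxobutyl)cyclohexyl acetate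
Product: 19 (1R,3S,4R)-4-hydroxy-3-[(3R)-3-hydroxy-3-methylhex-5-en-1-yl]-2,2,4-trimethylcyclohexyl acetate
Conditions: 9-allyl-10-phenyl-9-borabicyclo[3.3.2]decane (2 equiv) of the handedness that delivers the (R)-carbinol, Et2O, −78 °C; ethanolamine work-up
Reagents that add atoms: 9-allyl-10-phenyl-9-borabicyclo[3.3.2]decane, C=CCB1C2CCCC(CCC2)C1c1ccccc1
Why: Reagent-controlled asymmetric allylboration of a methyl ketone through a closed six-membered transition state that tells methyl from the CH2 chain should set the (R)-tertiary carbinol (allyl on the Si face) independently of the remote ring stereocenters.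

Step 13
Reactants: 19 (1R,3S,4R)-4-hydroxy-3-[(3R)-3-hydroxy-3-methylhex-5-en-1-yl]-2,2,4-trimethylcyclohexyl acetate
Product: 21 (1R,3S,4R)-3-[(3R)-3,5-dihydroxy-3-methylpentyl]-4-hydroxy-2,2,4-trimethylcyclohexyl acetate, via ozonide 20 (not isolated)
Conditions: O3, CH2Cl2, −78 °C; then NaBH4, MeOH, −78 to 0 °C
Reagents that add atoms: ozone, [O-][O+]=O
Why: Ozonolysis of the terminal alkene with in situ borohydride reduction of the ozonide gives the primary alcohol of the 1,3-diol, while the acetate and the tertiary alcohols stay inert at this temperature.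

Step 14
Reactants: 21 (1R,3S,4R)-3-[(3R)-3,5-dihydroxy-3-methylpentyl]-4-hydroxy-2,2,4-trimethylcyclohexyl acetate; 22 7-hydroxy-2H-chromen-2-one (umbelliferone)
Product: 23 (1R,3S,4R)-4-hydroxy-3-{(3R)-3-hydroxy-3-methyl-5-[(2-oxo-2H-chromen-7-yl)oxy]pentyl}-2,2,4-trimethylcyclohexyl acetate (CNP0333962.1)
Conditions: PPh3, DIAD, THF, 0 °C to rt
Reagents that add atoms: none
Why: Mitsunobu etherification, in which the acidic phenol displaces the activated primary hydroxyl while the two tertiary hydroxyls and the hindered acetate do not react.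

**Compound list**

1 | 4,4-dimethylcyclohexa-2,5-dien-1-one | CC1(C)C=CC(=O)C=C1 | starting material
2 | 2-(2-bromoethyl)-2-methyl-1,3-dioxolane | CC1(CCBr)OCCO1 | starting material
3 | [2-(2-methyl-1,3-dioxolan-2-yl)ethyl]magnesium bromide | CC1(CC[Mg]Br)OCCO1 | intermediate
4 | bromomagnesium (5R)-4,4-dimethyl-5-[2-(2-methyl-1,3-dioxolan-2-yl)ethyl]cyclohexa-1,5-dien-1-olate | CC1(C)C=CC(O[Mg]Br)=C[C@H]1CCC2(C)OCCO2 | intermediate
5 | (5R,6R)-4,4,6-trimethyl-5-[2-(2-methyl-1,3-dioxolan-2-yl)ethyl]cyclohex-2-en-1-one | CC1(C)C=CC(=O)[C@H](C)[C@H]1CCC2(C)OCCO2 | intermediate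
6 | 3,5,5-trimethyl-4-[2-(2-methyl-1,3-dioxolan-2-yl)ethyl]-7-oxabicyclo[4.1.0]heptan-2-one, epoxide anti to the side chain | CC1(C)[C@@H]2O[C@@H]2C(=O)[C@H](C)[C@H]1CCC3(C)OCCO3 | intermediate
7 | (1R,4S,5R)-4,6,6-trimethyl-5-[2-(2-methyl-1,3-dioxolan-2-yl)ethyl]cyclohex-2-en-1-ol | O[C@@H]1C=C[C@H](C)[C@@H](CCC2(C)OCCO2)C1(C)C | intermediate
8 | (4S,5R)-4,6,6-trimethyl-5-[2-(2-methyl-1,3-dioxolan-2-yl)ethyl]cyclohex-2-en-1-one | O=C1C=C[C@H](C)[C@@H](CCC2(C)OCCO2)C1(C)C | intermediate
9 | tert-butyldimethyl{[(5R)-4,6,6-trimethyl-5-[2-(2-methyl-1,3-dioxolan-2-yl)ethyl]cyclohexa-1,3-dien-1-yl]oxy}silane | CC(C)(C)[Si](C)(C)OC1=CC=C(C)[C@@H](CCC2(C)OCCO2)C1(C)C | intermediate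
10 | phenyl vinyl sulfone | C=CS(=O)(=O)c1ccccc1 | starting material
11 | 4-(tert-butyldimethylsilyloxy)-1,5,5-trimethyl-6-[2-(2-methyl-1,3-dioxolan-2-yl)ethyl]-8-(phenylsulfonyl)bicyclo[2.2.2]oct-2-ene, side chain syn to the alkene bridge, sulfonyl epimers | CC(C)(C)[Si](C)(C)O[C@@]12C(S(=O)(=O)c3ccccc3)C[C@@](C)(C=C1)[C@@H](CCC4(C)OCCO4)C2(C)C | intermediate
12 | 4-(tert-butyldimethylsilyloxy)-1,5,5-trimethyl-6-[2-(2-methyl-1,3-dioxolan-2-yl)ethyl]bicyclo[2.2.2]oct-2-ene, (6R), side chain syn to the alkene bridge | CC(C)(C)[Si](C)(C)O[C@@]12CC[C@@](C)(C=C1)[C@@H](CCC3(C)OCCO3)C2(C)C | intermediate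
13 | 1-(tert-butyldimethylsilyloxy)-2,2,4-trimethyl-3-[2-(2-methyl-1,3-dioxolan-2-yl)ethyl]cyclohexane-1,4-dicarbaldehyde, formyl groups cis to each other and to the side chain | CC(C)(C)[Si](C)(C)O[C@]1(C=O)CC[C@@](C)(C=O)[C@@H](CCC2(C)OCCO2)C1(C)C | intermediate
14 | 1-(tert-butyldimethylsilyloxy)-2,2,4-trimethyl-3-[2-(2-methyl-1,3-dioxolan-2-yl)ethyl]cyclohexane-1,4-diyl diformate, formyloxy groups cis to the side chain | CC(C)(C)[Si](C)(C)O[C@]1(OC=O)CC[C@@](C)(OC=O)[C@@H](CCC2(C)OCCO2)C1(C)C | intermediate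
15 | (3S,4R)-4-hydroxy-2,2,4-trimethyl-3-[2-(2-methyl-1,3-dioxolan-2-yl)ethyl]cyclohexan-1-one | O=C1CC[C@@](C)(O)[C@@H](CCC2(C)OCCO2)C1(C)C | intermediate
16 | (1R,2S,4R)-1,3,3-trimethyl-2-[2-(2-methyl-1,3-dioxolan-2-yl)ethyl]cyclohexane-1,4-diol | O[C@@H]1CC[C@@](C)(O)[C@@H](CCC2(C)OCCO2)C1(C)C | intermediate
17 | 4-[(1S,3R,6R)-3,6-dihydroxy-2,2,6-trimethylcyclohexyl]butan-2-one | O[C@@H]1CC[C@@](C)(O)[C@@H](CCC(C)=O)C1(C)C | intermediate
18 | (1R,3S,4R)-4-hydroxy-2,2,4-trimethyl-3-(3-oxobutyl)cyclohexyl acetate | CC(=O)O[C@@H]1CC[C@@](C)(O)[C@@H](CCC(C)=O)C1(C)C | intermediate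
19 | (1R,3S,4R)-4-hydroxy-3-[(3R)-3-hydroxy-3-methylhex-5-en-1-yl]-2,2,4-trimethylcyclohexyl acetate | CC(=O)O[C@@H]1CC[C@@](C)(O)[C@@H](CC[C@@](C)(O)CC=C)C1(C)C | intermediate
20 | (1R,3S,4R)-4-hydroxy-3-[(3R)-3-hydroxy-3-methyl-4-(1,2,4-trioxolan-3-yl)butyl]-2,2,4-trimethylcyclohexyl acetate | CC(=O)O[C@@H]1CC[C@@](C)(O)[C@@H](CC[C@@](C)(O)CC2OCOO2)C1(C)C | intermediate
21 | (1R,3S,4R)-3-[(3R)-3,5-dihydroxy-3-methylpentyl]-4-hydroxy-2,2,4-trimethylcyclohexyl acetate | CC(=O)O[C@@H]1CC[C@@](C)(O)[C@@H](CC[C@@](C)(O)CCO)C1(C)C | intermediate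
22 | 7-hydroxy-2H-chromen-2-one (umbelliferone) | Oc1ccc2ccc(=O)oc2c1 | starting material
23 | (1R,3S,4R)-4-hydroxy-3-{(3R)-3-hydroxy-3-methyl-5-[(2-oxo-2H-chromen-7-yl)oxy]pentyl}-2,2,4-trimethylcyclohexyl acetate | CC(=O)O[C@@H]1CC[C@@](C)(O)[C@@H](CC[C@@](C)(O)CCOc2ccc3ccc(=O)oc3c2)C1(C)C | target

**Step count and risks**

Total step count: 14. Longest linear sequence: 14 (from 1 and 2 to 23).

Steps most likely to fail:

Step 6. What may go wrong: erosion of π-facial selectivity, or a cycloaddition that stalls because both diene termini are fully substituted and one is next to the gem-dimethyl carbon. The fallback sets out from 9 and changes the two-carbon partner to nitroethylene (freshly prepared, toluene, −20 °C to rt), which should react well below the temperature needed for the sulfone and give the nitro adduct 4-(tert-butyldimethylsilyloxy)-1,5,5-trimethyl-6-[2-(2-methyl-1,3-dioxolan-2-yl)ethyl]-8-nitrobicyclo[2.2.2]oct-2-ene F1. Radical denitration (Bu3SnH, AIBN, toluene, 110 °C) then removes the nitro group, and the route is rejoined at 12.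

Step 9. What may go wrong: migration of hydrogen in place of carbon at the silyloxy-bearing aldehyde, or further oxidation of the freed ketone to a lactone by excess peracid. The fallback sets out from 12 and keeps the peracid away from the silyloxy carbon. Dihydroxylation (OsO4 cat., N-methylmorpholine N-oxide, acetone/water) should give the bridge diol 4-(tert-butyldimethylsilyloxy)-1,5,5-trimethyl-6-[2-(2-methyl-1,3-dioxolan-2-yl)ethyl]bicyclo[2.2.2]octane-2,3-diol F2. Bu4NF (THF) frees the bridgehead hydroxyl to give 1,5,5-trimethyl-6-[2-(2-methyl-1,3-dioxolan-2-yl)ethyl]bicyclo[2.2.2]octane-2,3,4-triol F3. NaIO4 (2 equiv, THF/water) cleaves both C–C bonds of the triol to the keto aldehyde (1R,2R)-1,3,3-trimethyl-2-[2-(2-methyl-1,3-dioxolan-2-yl)ethyl]-4-oxocyclohexane-1-carbaldehyde F4. A single Baeyer–Villiger oxidation of the tertiary aldehyde (mCPBA 1.1 equiv, NaHCO3, CH2Cl2, 0 °C) gives (1R,2S)-1,3,3-trimethyl-2-[2-(2-methyl-1,3-dioxolan-2-yl)ethyl]-4-oxocyclohexyl formate F5, and K2CO3 in MeOH returns to 15.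

Step 12. What may go wrong: poor discrimination of methyl against the CH2 chain at the remote ketone, or protonolysis of the allylborane by the free tertiary hydroxyl. The fallback sets out from 17 (before acetylation) and builds the carbinol by epoxide chemistry.
- Horner–Wadsworth–Emmons olefination ((EtO)2P(O)CH2CO2Et, NaH, THF; E isomer separated) gives ethyl (2E)-5-[(1S,3R,6R)-3,6-dihydroxy-2,2,6-trimethylcyclohexyl]-3-methylpent-2-enoate F6.
- i-Bu2AlH (CH2Cl2, −78 °C) gives (1R,2S,4R)-2-[(3E)-5-hydroxy-3-methylpent-3-en-1-yl]-1,3,3-trimethylcyclohexane-1,4-diol F7.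
- Sharpless asymmetric epoxidation (Ti(OiPr)4, D-(−)-diethyl tartrate, t-BuOOH, 4 Å sieves, CH2Cl2, −20 °C) gives (1R,2S,4R)-2-{2-[(2R,3R)-3-(hydroxymethyl)-2-methyloxiran-2-yl]ethyl}-1,3,3-trimethylcyclohexane-1,4-diol F8.
- NaAlH2(OCH2CH2OMe)2 (THF, 0 °C) opens the epoxide at the carbon next to the CH2OH group to give (1R,2S,4R)-2-[(3R)-3,5-dihydroxy-3-methylpentyl]-1,3,3-trimethylcyclohexane-1,4-diol F9.
- Mitsunobu reaction with 22 (PPh3, DIAD, THF) at the primary hydroxyl gives 7-{[(3R)-5-[(1S,3R,6R)-3,6-dihydroxy-2,2,6-trimethylcyclohexyl]-3-hydroxy-3-methylpentyl]oxy}-2H-chromen-2-one F10.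
- Ac2O/pyridine/DMAP acetylates the secondary hydroxyl only, and the route ends at 23.

**Further compounds**

F1 | step 6 | 4-(tert-butyldimethylsilyloxy)-1,5,5-trimethyl-6-[2-(2-methyl-1,3-dioxolan-2-yl)ethyl]-8-nitrobicyclo[2.2.2]oct-2-ene, side chain syn to the alkene bridge | CC(C)(C)[Si](C)(C)O[C@@]12C([N+](=O)[O-])C[C@@](C)(C=C1)[C@@H](CCC3(C)OCCO3)C2(C)C
F2 | step 9 | 4-(tert-butyldimethylsilyloxy)-1,5,5-trimethyl-6-[2-(2-methyl-1,3-dioxolan-2-yl)ethyl]bicyclo[2.2.2]octane-2,3-diol | CC(C)(C)[Si](C)(C)O[C@@]12CC[C@@](C)(C(O)C1O)[C@@H](CCC3(C)OCCO3)C2(C)C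
F3 | step 9 | 1,5,5-trimethyl-6-[2-(2-methyl-1,3-dioxolan-2-yl)ethyl]bicyclo[2.2.2]octane-2,3,4-triol | O[C@@]12CC[C@@](C)(C(O)C1O)[C@@H](CCC3(C)OCCO3)C2(C)C
F4 | step 9 | (1R,2R)-1,3,3-trimethyl-2-[2-(2-methyl-1,3-dioxolan-2-yl)ethyl]-4-oxocyclohexane-1-carbaldehyde | O=C1CC[C@@](C)(C=O)[C@@H](CCC2(C)OCCO2)C1(C)C
F5 | step 9 | (1R,2S)-1,3,3-trimethyl-2-[2-(2-methyl-1,3-dioxolan-2-yl)ethyl]-4-oxocyclohexyl formate | O=C1CC[C@@](C)(OC=O)[C@@H](CCC2(C)OCCO2)C1(C)C
F6 | step 12 | ethyl (2E)-5-[(1S,3R,6R)-3,6-dihydroxy-2,2,6-trimethylcyclohexyl]-3-methylpent-2-enoate | O[C@@H]1CC[C@@](C)(O)[C@@H](CC/C(C)=C/C(=O)OCC)C1(C)C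
F7 | step 12 | (1R,2S,4R)-2-[(3E)-5-hydroxy-3-methylpent-3-en-1-yl]-1,3,3-trimethylcyclohexane-1,4-diol | O[C@@H]1CC[C@@](C)(O)[C@@H](CC/C(C)=C/CO)C1(C)C
F8 | step 12 | (1R,2S,4R)-2-{2-[(2R,3R)-3-(hydroxymethyl)-2-methyloxiran-2-yl]ethyl}-1,3,3-trimethylcyclohexane-1,4-diol | O[C@@H]1CC[C@@](C)(O)[C@@H](CC[C@@]2(C)O[C@@H]2CO)C1(C)C
F9 | step 12 | (1R,2S,4R)-2-[(3R)-3,5-dihydroxy-3-methylpentyl]-1,3,3-trimethylcyclohexane-1,4-diol | O[C@@H]1CC[C@@](C)(O)[C@@H](CC[C@@](C)(O)CCO)C1(C)C
F10 | step 12 | 7-{[(3R)-5-[(1S,3R,6R)-3,6-dihydroxy-2,2,6-trimethylcyclohexyl]-3-hydroxy-3-methylpentyl]oxy}-2H-chromen-2-one | O[C@@H]1CC[C@@](C)(O)[C@@H](CC[C@@](C)(O)CCOc2ccc3ccc(=O)oc3c2)C1(C)C
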